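**Plan**
Numbering (drimane): ring A = C1–C5 and C10 (C3 ketone, C4 gem-dimethyl), ring B = C5–C10 (C7=C8), C11 = the OCH2 on C9. Retrosynthetic cuts, in order: the aryl ether O–C11, the C7=C8 alkene of ring B, C5–C6 together with one C4–CH3 bond, the other C4–CH3 bond, the C3 oxygen, and finally C9–C10.
Enabling feature: C3, C4 and C5 of ring A are the carbonyl, α- and β-carbons of a 2-methylcyclohex-2-enone whose γ-carbon is the quaternary C10, so the C6 unit and the second C4 methyl can be added across C4=C5 in one flask.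
Forward order: ring A is bought as 3-methylcyclohex-2-en-1-one, the C9 chain is attached by an Ireland–Claisen rearrangement, the ring A enone is built and doubly functionalised, ring B closes last by ring-closing metathesis, and isofraxidin is attached at the end.
Stereochemistry: C10 comes from a CBS-derived (R)-carbinol by suprafacial [3,3] transfer, C9 from the ketene acetal geometry and a boat transition state in the same step, and C5 from allylation anti to the C9 chain on C10.

Key step: step 9

Remark: with the (S)-oxazaborolidine the alkenyl carbon of 1 is assumed to act as the larger carbonyl substituent, as aryl does in aryl methyl ketones, which leads to the (R)-alcohol.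

Step 1
Reactants: 1 3-methylcyclohex-2-en-1-one
Product: 2 (1R)-3-methylcyclohex-2-en-1-ol
Conditions: (S)-1-methyl-3,3-diphenyltetrahydro-1H,3H-pyrrolo[1,2-c][1,3,2]oxazaborole (10 mol %), BH3·SMe2, THF, −20 °C, slow addition of 1; MeOH quench
Reagents that add atoms: none
Why: Corey–Bakshi–Shibata reduction: the ketone oxygen binds to the ring boron of the catalyst–borane complex with the alkenyl flank (the larger group) turned away from the catalyst, and hydride is passed from the N-bound BH3 to one carbonyl face, which with the (S)-catalyst should give the (R)-carbinol that later fixes C10; 1,2-reduction is faster than hydroboration of the trisubstituted alkene at this temperature.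

Step 2
Reactants: 2 (1R)-3-methylcyclohex-2-en-1-ol; 3 3-methylbut-2-enoic acid
Product: 4 (1R)-3-methylcyclohex-2-en-1-yl 3-methylbut-2-enoate
Conditions: DCC, DMAP (cat.), CH2Cl2, 0 °C → rt
Reagents that add atoms: none
Why: Steglich esterification, whose neutral conditions avoid ionisation of the allylic carbinol (which would scramble its configuration); the conjugated acid cannot isomerise during acylation and gives the same extended enolate as its β,γ-unsaturated isomer.

Step 3
Reactants: 4 (1R)-3-methylcyclohex-2-en-1-yl 3-methylbut-2-enoate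
Product: 8 (2R)-3-methyl-2-[(1S)-1-methylcyclohex-2-en-1-yl]but-3-enoic acid, via lithium dienolate 5 (not isolated), via silyl ketene acetal 6 (not isolated), via trimethylsilyl ester 7 (not isolated)
Conditions: LDA, THF, −78 °C; Me3SiCl, −78 °C → rt, then 50 °C; H2O/H+ work-up
Reagents that add atoms: none
Why: Ireland–Claisen rearrangement: LDA bound to the carbonyl oxygen of the s-cis ester removes a hydrogen of the syn γ-methyl group, so that dienolate 5 and ketene acetal 6 carry the isopropenyl group cis to the metalated oxygen; the [3,3] shift is suprafacial on the ring face that bears the C–O bond, which transfers the carbinol configuration to the quaternary C10, and the boat transition state usual for cyclohex-2-enyl esters, with isopropenyl and OSiMe3 both turned away from the ring, sets C9.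

Step 4
Reactants: 8 (2R)-3-methyl-2-[(1S)-1-methylcyclohex-2-en-1-yl]but-3-enoic acid
Product: 9 (2R)-3-methyl-2-[(1S)-1-methylcyclohex-2-en-1-yl]but-3-en-1-ol
Conditions: LiAlH4, THF, 0 °C → reflux; aqueous work-up
Reagents that add atoms: none
Why: Hydride reduction of the carboxylic acid (as its lithium carboxylate, which cannot enolise towards C9) to the primary alcohol C11; both alkenes are inert to LiAlH4.

Step 5
Reactants: 9 (2R)-3-methyl-2-[(1S)-1-methylcyclohex-2-en-1-yl]but-3-en-1-ol
Product: 10 tri(propan-2-yl){[(2R)-3-methyl-2-[(1S)-1-methylcyclohex-2-en-1-yl]but-3-en-1-yl]oxy}silane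
Conditions: TIPSCl, imidazole, DMF, rt
Reagents that add atoms: chlorotri(propan-2-yl)silane CC(C)[Si](Cl)(C(C)C)C(C)C
Why: Imidazole-promoted silylation of the unhindered primary alcohol; the triisopropylsilyl ether is chosen because it should survive chromium oxidation, palladium coupling, the silicon Lewis acid, MeLi and the ruthenium catalyst, and because its bulk enlarges the C9 chain that has to direct step 9.

Step 6
Reactants: 10 tri(propan-2-yl){[(2R)-3-methyl-2-[(1S)-1-methylcyclohex-2-en-1-yl]but-3-en-1-yl]oxy}silane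
Product: 11 (4S)-4-methyl-4-[(2R)-3-methyl-1-{[tri(propan-2-yl)silyl]oxy}but-3-en-2-yl]cyclohex-2-en-1-one
Conditions: CrO3, 3,5-dimethylpyrazole, CH2Cl2, −20 °C
Reagents that add atoms: chromium trioxide O=[Cr](=O)=O
Why: Allylic oxidation with the CrO3–3,5-dimethylpyrazole complex: C3 is the only secondary allylic CH2 of the ring alkene (its other allylic carbon, C10, is quaternary) and the oxygen enters at C3, the unhindered end of the allyl system, whereas the isopropenyl group offers only a primary methyl and a shielded tertiary C–H.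

Step 7
Reactants: 11 (4S)-4-methyl-4-[(2R)-3-methyl-1-{[tri(propan-2-yl)silyl]oxy}but-3-en-2-yl]cyclohex-2-en-1-one
Product: 12 (4R)-2-iodo-4-methyl-4-[(2R)-3-methyl-1-{[tri(propan-2-yl)silyl]oxy}but-3-en-2-yl]cyclohex-2-en-1-one
Conditions: I2, pyridine/CH2Cl2, 0 °C → rt
Reagents that add atoms: iodine II
Why: α-Iodination of the enone by addition–elimination (pyridine adds to C5, the enolate is iodinated at C4 and pyridine is expelled); the isolated alkenes and the silyl ether are not affected.

Step 8
Reactants: 12 (4R)-2-iodo-4-methyl-4-[(2R)-3-methyl-1-{[tri(propan-2-yl)silyl]oxy}but-3-en-2-yl]cyclohex-2-en-1-one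
Product: 13 (4S)-2,4-dimethyl-4-[(2R)-3-methyl-1-{[tri(propan-2-yl)silyl]oxy}but-3-en-2-yl]cyclohex-2-en-1-one
Conditions: MeB(OH)2, Pd(OAc)2 (5 mol %), SPhos (10 mol %), K3PO4, toluene/H2O, 80 °C
Reagents that add atoms: methylboronic acid CB(O)O
Why: Suzuki–Miyaura coupling of the alkenyl iodide with methylboronic acid, oxidative addition into the C(sp2)–I bond of an α-iodoenone being fast; no stereocentre is touched and the enone stays in place.

Step 9
Reactants: 13 (4S)-2,4-dimethyl-4-[(2R)-3-methyl-1-{[tri(propan-2-yl)silyl]oxy}but-3-en-2-yl]cyclohex-2-en-1-one; 14 allyltrimethylsilane; 15 iodomethane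
Product: 18 (3R,4S)-2,2,4-trimethyl-4-[(2R)-3-methyl-1-{[tri(propan-2-yl)silyl]oxy}but-3-en-2-yl]-3-(prop-2-en-1-yl)cyclohexan-1-one, via trimethylsilyl enol ether 16 (not isolated), via lithium enolate 17 (not isolated)
Conditions: 14 (3 equiv), Tf2NH (10 mol %, forms Me3SiNTf2), CH2Cl2, −78 → −40 °C; Et3N (0.2 equiv), evaporate; MeLi, THF, 0 °C → rt; 15, DMPU, −78 → 0 °C
Reagents that add atoms: none
Why: Tf2NH and the allylsilane give Me3SiNTf2, which silylates the enone oxygen of 13; allylsilane 14 then adds to C5 of the silyloxyallyl cation and hands its silyl group on, so the catalyst is regenerated and the trimethylsilyl enol ether 16 is formed with its double bond fixed between C3 and C4 (a silicon Lewis acid is chosen because the chlorotitanium enolate left by TiCl4 would not be alkylated by iodomethane). MeLi cleaves the O–Si bond of 16 to the lithium enolate 17, which iodomethane alkylates at C4, so that C5–C6 and the second C4–CH3 bond arise in one flask; the closest known reaction types are the Hosomi–Sakurai conjugate allylation and the regiospecific alkylation of a lithium enolate released from its silyl enol ether. No ring is closed in this step. C5 is the only new stereocentre and is controlled by the quaternary C10 next to it: in the reacting half-chair the branched C9 substituent is pseudoaxial and the allylsilane enters C5 along the axial trajectory on the opposite ring face, the small C10 methyl group being the only gauche neighbour of the incoming nucleophile. The step needs 1,4- instead of 1,2-addition (secured by the soft π-nucleophile and oxygen activation), attack on one face of C5 (secured by the size difference between the methyl group and the C9 chain with its triisopropylsilyloxy group) and methylation at C4 instead of C2 (secured by the position of the enol ether). The allyl group and the C9 chain thereby end trans-diequatorial on ring A, as the trans ring fusion made in step 10 requires.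

Step 10
Reactants: 18 (3R,4S)-2,2,4-trimethyl-4-[(2R)-3-methyl-1-{[tri(propan-2-yl)silyl]oxy}but-3-en-2-yl]-3-(prop-2-en-1-yl)cyclohexan-1-one
Product: 19 (4aS,5R,8aR)-1,1,4a,6-tetramethyl-5-({[tri(propan-2-yl)silyl]oxy}methyl)-3,4,4a,5,8,8a-hexahydronaphthalen-2(1H)-one
Conditions: second-generation Hoveyda–Grubbs catalyst [RuCl2(H2IMes)(=CH–C6H4-2-OiPr)] (5 mol %), toluene, 80 °C
Reagents that add atoms: none
Why: Ring-closing metathesis: the allyl and isopropenyl groups are held trans-diequatorial on the ring A chair, so the six-membered ring B closes by loss of ethene with the trisubstituted C7=C8 alkene in place and the trans ring fusion already fixed by C5 and C10.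

Step 11
Reactants: 19 (4aS,5R,8aR)-1,1,4a,6-tetramethyl-5-({[tri(propan-2-yl)silyl]oxy}methyl)-3,4,4a,5,8,8a-hexahydronaphthalen-2(1H)-one
Product: 20 (4aS,5R,8aR)-5-(hydroxymethyl)-1,1,4a,6-tetramethyl-3,4,4a,5,8,8a-hexahydronaphthalen-2(1H)-one
Conditions: Bu4NF, THF, rt
Reagents that add atoms: none
Why: Fluoride-induced cleavage of the Si–O bond, driven by the strong Si–F bond; ketone, alkene and the three stereocentres are inert.

Step 12
Reactants: 20 (4aS,5R,8aR)-5-(hydroxymethyl)-1,1,4a,6-tetramethyl-3,4,4a,5,8,8a-hexahydronaphthalen-2(1H)-one; 21 isofraxidin (7-hydroxy-6,8-dimethoxy-2H-chromen-2-one)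
Product: 22 6,8-dimethoxy-7-{[(1R,4aR,8aS)-2,5,5,8a-tetramethyl-6-oxo-1,4,4a,5,6,7,8,8a-octahydronaphthalen-1-yl]methoxy}-2H-chromen-2-one
Conditions: PPh3, DIAD, THF, 0 °C → rt
Reagents that add atoms: none
Why: Mitsunobu etherification: the acidic 7-hydroxycoumarin protonates the betaine from PPh3 and DIAD, the primary alcohol is activated as its alkoxyphosphonium salt and the phenoxide displaces Ph3PO at the non-stereogenic C11, so that C9 keeps its configuration.

**Compound list**
1 | 3-methylcyclohex-2-en-1-one | CC1=CC(=O)CCC1 | starting material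
2 | (1R)-3-methylcyclohex-2-en-1-ol | CC1=C[C@H](O)CCC1 | intermediate
3 | 3-methylbut-2-enoic acid | CC(C)=CC(O)=O | starting material
4 | (1R)-3-methylcyclohex-2-en-1-yl 3-methylbut-2-enoate | CC(C)=CC(=O)O[C@H]1C=C(C)CCC1 | intermediate
5 | lithium (1E)-3-methyl-1-{[(1R)-3-methylcyclohex-2-en-1-yl]oxy}buta-1,3-dien-1-olate (isopropenyl cis to OLi) | C=C(C)/C=C(\O[Li])O[C@H]1C=C(C)CCC1 | intermediate
6 | trimethyl{[(1Z)-3-methyl-1-{[(1R)-3-methylcyclohex-2-en-1-yl]oxy}buta-1,3-dien-1-yl]oxy}silane (isopropenyl cis to OSiMe3) | C=C(C)/C=C(\O[Si](C)(C)C)O[C@H]1C=C(C)CCC1 | intermediate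
7 | trimethylsilyl (2R)-3-methyl-2-[(1S)-1-methylcyclohex-2-en-1-yl]but-3-enoate | C1CC[C@](C)([C@H](C(=O)O[Si](C)(C)C)C(C)=C)C=C1 | intermediate
8 | (2R)-3-methyl-2-[(1S)-1-methylcyclohex-2-en-1-yl]but-3-enoic acid | C1CC[C@](C)([C@H](C(O)=O)C(C)=C)C=C1 | intermediate
9 | (2R)-3-methyl-2-[(1S)-1-methylcyclohex-2-en-1-yl]but-3-en-1-ol | C1CC[C@](C)([C@H](CO)C(C)=C)C=C1 | intermediate
10 | tri(propan-2-yl){[(2R)-3-methyl-2-[(1S)-1-methylcyclohex-2-en-1-yl]but-3-en-1-yl]oxy}silane | C1CC[C@](C)([C@H](CO[Si](C(C)C)(C(C)C)C(C)C)C(C)=C)C=C1 | intermediate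
11 | (4S)-4-methyl-4-[(2R)-3-methyl-1-{[tri(propan-2-yl)silyl]oxy}but-3-en-2-yl]cyclohex-2-en-1-one | O=C1CC[C@](C)([C@H](CO[Si](C(C)C)(C(C)C)C(C)C)C(C)=C)C=C1 | intermediate
12 | (4R)-2-iodo-4-methyl-4-[(2R)-3-methyl-1-{[tri(propan-2-yl)silyl]oxy}but-3-en-2-yl]cyclohex-2-en-1-one | O=C1CC[C@](C)([C@H](CO[Si](C(C)C)(C(C)C)C(C)C)C(C)=C)C=C1I | intermediate
13 | (4S)-2,4-dimethyl-4-[(2R)-3-methyl-1-{[tri(propan-2-yl)silyl]oxy}but-3-en-2-yl]cyclohex-2-en-1-one | O=C1CC[C@](C)([C@H](CO[Si](C(C)C)(C(C)C)C(C)C)C(C)=C)C=C1C | intermediate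
14 | allyltrimethylsilane | C=CC[Si](C)(C)C | starting material
15 | iodomethane | CI | starting material
16 | trimethyl{[(3R,4S)-2,4-dimethyl-4-[(2R)-3-methyl-1-{[tri(propan-2-yl)silyl]oxy}but-3-en-2-yl]-3-(prop-2-en-1-yl)cyclohex-1-en-1-yl]oxy}silane | C[Si](C)(C)OC=1CC[C@](C)([C@H](CO[Si](C(C)C)(C(C)C)C(C)C)C(C)=C)[C@@H](CC=C)C=1C | intermediate
17 | lithium (3R,4S)-2,4-dimethyl-4-[(2R)-3-methyl-1-{[tri(propan-2-yl)silyl]oxy}but-3-en-2-yl]-3-(prop-2-en-1-yl)cyclohex-1-en-1-olate | [Li]OC=1CC[C@](C)([C@H](CO[Si](C(C)C)(C(C)C)C(C)C)C(C)=C)[C@@H](CC=C)C=1C | intermediate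
18 | (3R,4S)-2,2,4-trimethyl-4-[(2R)-3-methyl-1-{[tri(propan-2-yl)silyl]oxy}but-3-en-2-yl]-3-(prop-2-en-1-yl)cyclohexan-1-one | O=C1CC[C@](C)([C@H](CO[Si](C(C)C)(C(C)C)C(C)C)C(C)=C)[C@@H](CC=C)C1(C)C | intermediate
19 | (4aS,5R,8aR)-1,1,4a,6-tetramethyl-5-({[tri(propan-2-yl)silyl]oxy}methyl)-3,4,4a,5,8,8a-hexahydronaphthalen-2(1H)-one (trans-fused; CH2O on C9 anti to the angular methyl) | CC(C)[Si](C(C)C)(C(C)C)OC[C@@H]1C(C)=CC[C@H]2C(C)(C)C(=O)CC[C@]12C | intermediate
20 | (4aS,5R,8aR)-5-(hydroxymethyl)-1,1,4a,6-tetramethyl-3,4,4a,5,8,8a-hexahydronaphthalen-2(1H)-one | OC[C@@H]1C(C)=CC[C@H]2C(C)(C)C(=O)CC[C@]12C | intermediate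
21 | isofraxidin (7-hydroxy-6,8-dimethoxy-2H-chromen-2-one) | COc1cc2ccc(=O)oc2c(OC)c1O | starting material
22 | 6,8-dimethoxy-7-{[(1R,4aR,8aS)-2,5,5,8a-tetramethyl-6-oxo-1,4,4a,5,6,7,8,8a-octahydronaphthalen-1-yl]methoxy}-2H-chromen-2-one | COc1cc2ccc(=O)oc2c(OC)c1OC[C@@H]1C(C)=CC[C@H]2C(C)(C)C(=O)CC[C@]12C | target

Total steps: 12. Longest linear sequence: 12 steps (1 to 22).

**Steps most likely to fail**

Step 9. The allylsilane may add to both faces of C5 if the methyl group and the C9 chain on C10 do not differ enough in the transition state. The isopropenyl group may also attack the silylated enone in a cation–olefin cyclisation. The fallback sets C5 under ring-fusion control instead. It sets out from 13: enol ether 16 is generated as in step 9 and, in place of the MeLi/iodomethane stage, is dehydrogenated with Pd(OAc)2 in MeCN (Saegusa–Ito oxidation) to (4R)-2,4-dimethyl-4-[(2R)-3-methyl-1-{[tri(propan-2-yl)silyl]oxy}but-3-en-2-yl]-3-(prop-2-en-1-yl)cyclohex-2-en-1-one F1, in which C5 is trigonal, so that both C5 epimers of 16 converge. Ring-closing metathesis with the ruthenium catalyst of step 10 closes ring B to the dienone (4aR,5R)-1,4a,6-trimethyl-5-({[tri(propan-2-yl)silyl]oxy}methyl)-4,4a,5,8-tetrahydronaphthalen-2(3H)-one F2. Lithium in liquid ammonia/THF with one equivalent of t-BuOH at −78 °C reduces the enone with axial protonation of C5, which should give the trans-fused lithium (4aS,5R,8aR)-1,4a,6-trimethyl-5-({[tri(propan-2-yl)silyl]oxy}methyl)-3,4,4a,5,8,8a-hexahydronaphthalen-2-olate F3. Iodomethane added to the same flask methylates C4 (Birch-type reductive alkylation), and the route is rejoined at 19.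

Step 3. The C9 configuration may erode if the dienolate forms as a mixture of geometric isomers, because each isomer passes its geometry on to C9. The fallback locks the geometry by chelation and sets out from 2. Steglich esterification with 3-hydroxy-3-methylbutanoic acid should give (1R)-3-methylcyclohex-2-en-1-yl 3-hydroxy-3-methylbutanoate F4. Two equivalents of LDA in THF at −78 °C give the dilithium alkoxide–enolate of that ester F5, in which lithium bridging of the two oxygens holds the carbinol carbon cis to the enolate oxygen. On warming it should rearrange through the same boat arrangement and give, after acidification, (2S)-3-hydroxy-3-methyl-2-[(1S)-1-methylcyclohex-2-en-1-yl]butanoic acid F6. LiAlH4 reduces it to (2R)-3-methyl-2-[(1S)-1-methylcyclohex-2-en-1-yl]butane-1,3-diol F7. TIPSCl/imidazole silylates only the primary hydroxyl to (3R)-2-methyl-3-[(1S)-1-methylcyclohex-2-en-1-yl]-4-{[tri(propan-2-yl)silyl]oxy}butan-2-ol F8. Dehydration of the tertiary alcohol with SOCl2/pyridine at 0 °C, towards a methyl group and away from the shielded C9–H, rejoins the route at 10.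

Step 12. Displacement at the β-branched C11 by a phenol flanked by two methoxy groups may be slow, so that the alkoxyphosphonium intermediate is diverted to elimination or to alkylation of the hydrazide. The fallback separates activation from substitution and sets out from 20. MsCl/Et3N in CH2Cl2 at 0 °C gives [(1R,4aR,8aS)-2,5,5,8a-tetramethyl-6-oxo-1,4,4a,5,6,7,8,8a-octahydronaphthalen-1-yl]methyl methanesulfonate F9. This is displaced by the caesium phenoxide of 21 (Cs2CO3, DMF, 60 °C) in a Williamson ether synthesis, which arrives at 22.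

**Further compounds**
F1 | step 9 | (4R)-2,4-dimethyl-4-[(2R)-3-methyl-1-{[tri(propan-2-yl)silyl]oxy}but-3-en-2-yl]-3-(prop-2-en-1-yl)cyclohex-2-en-1-one | O=C1CC[C@](C)([C@H](CO[Si](C(C)C)(C(C)C)C(C)C)C(C)=C)C(CC=C)=C1C
F2 | step 9 | (4aR,5R)-1,4a,6-trimethyl-5-({[tri(propan-2-yl)silyl]oxy}methyl)-4,4a,5,8-tetrahydronaphthalen-2(3H)-one | CC(C)[Si](C(C)C)(C(C)C)OC[C@@H]1C(C)=CCC2=C(C)C(=O)CC[C@]12C
F3 | step 9 | lithium (4aS,5R,8aR)-1,4a,6-trimethyl-5-({[tri(propan-2-yl)silyl]oxy}methyl)-3,4,4a,5,8,8a-hexahydronaphthalen-2-olate | CC(C)[Si](C(C)C)(C(C)C)OC[C@@H]1C(C)=CC[C@H]2C(C)=C(O[Li])CC[C@]12C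
F4 | step 3 | (1R)-3-methylcyclohex-2-en-1-yl 3-hydroxy-3-methylbutanoate | CC(C)(O)CC(=O)O[C@H]1C=C(C)CCC1
F5 | step 3 | dilithium alkoxide–enolate of F4 (carbinol carbon cis to the enolate oxygen) | [Li]OC(C)(C)/C=C(\O[Li])O[C@H]1C=C(C)CCC1
F6 | step 3 | (2S)-3-hydroxy-3-methyl-2-[(1S)-1-methylcyclohex-2-en-1-yl]butanoic acid | C1CC[C@](C)([C@H](C(O)=O)C(C)(C)O)C=C1
F7 | step 3 | (2R)-3-methyl-2-[(1S)-1-methylcyclohex-2-en-1-yl]butane-1,3-diol | C1CC[C@](C)([C@H](CO)C(C)(C)O)C=C1
F8 | step 3 | (3R)-2-methyl-3-[(1S)-1-methylcyclohex-2-en-1-yl]-4-{[tri(propan-2-yl)silyl]oxy}butan-2-ol | C1CC[C@](C)([C@H](CO[Si](C(C)C)(C(C)C)C(C)C)C(C)(C)O)C=C1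
F9 | step 12 | [(1R,4aR,8aS)-2,5,5,8a-tetramethyl-6-oxo-1,4,4a,5,6,7,8,8a-octahydronaphthalen-1-yl]methyl methanesulfonate | CS(=O)(=O)OC[C@@H]1C(C)=CC[C@H]2C(C)(C)C(=O)CC[C@]12C
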